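**Retrosynthetic overview**

- The target is (2R)-β-tocotrienol; the last operation removes a triisopropylsilyl (TIPS) group from O6.
- Key disconnection: O1–C8a and C8–CH3. O1 and the C8 methyl sit on the neighbouring benzene carbons C8a and C8, the pattern left when a nucleophile and an electrophile add across a C8≡C8a aryne. The tethered C2 tertiary alkoxide and CH3I are added across the aryne made from a C8a chloride; this closes the dihydropyran ring, the only ring built (the benzene ring is bought).
- The chloroarene carbinol comes from a B-alkyl Suzuki coupling (C4–C4a bond) of a 3-bromo-4-chloro-2-methylphenyl TIPS ether with the 9-BBN adduct of (R)-geranyllinalool.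
- (R)-Geranyllinalool comes from geranylgeraniol by Sharpless epoxidation (sets the future C2), iodide formation and zinc opening; the aryl bromide comes from 3-bromo-2-methylphenol by para-chlorination and silylation.

Key step: step 7

Remark: chroman numbering (O1, C2, C3, C4, C4a, C5, C6, C7, C8, C8a) is used for the aryl carbons of all intermediates. C2 of the target is (R); this carbon is C3 of the acyclic intermediates, and the enantiomeric purity of the route is that set in step 3.

**Step 1**
Reactants: 1 3-bromo-2-methylphenol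
Product: 2 3-bromo-4-chloro-2-methylphenol
Conditions: SO2Cl2 (1.05 equiv), Ph2S (cat.), AlCl3 (cat.), CH2Cl2, 0 °C to rt
Reagents that add atoms: sulfuryl chloride, O=S(=O)(Cl)Cl
Why: Electrophilic aromatic chlorination in which OH is the dominant director, one ortho position is blocked by CH3 and the sulfide/AlCl3-modified reagent is para-selective, so chlorine should enter C4, para to OH.

**Step 2**
Reactants: 2 3-bromo-4-chloro-2-methylphenol
Product: 3 (3-bromo-4-chloro-2-methylphenoxy)triisopropylsilane
Conditions: TIPSOTf, 2,6-lutidine, CH2Cl2, 0 °C to rt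
Reagents that add atoms: triisopropylsilyl trifluoromethanesulfonate, CC(C)[Si](OS(=O)(=O)C(F)(F)F)(C(C)C)C(C)C
Why: Standard O-silylation of a phenol with a silyl triflate; the bulky TIPS ether is chosen because it should survive aqueous phosphate and lithium amide base and is a poor ortho-directing group.

**Step 3**
Reactants: 4 (2E,6E,10E)-geranylgeraniol
Product: 5 (2R,3R)-2,3-epoxygeranylgeraniol, [(2R,3R)-3-methyl-3-[(3E,7E)-4,8,12-trimethyltrideca-3,7,11-trien-1-yl]oxiran-2-yl]methanol
Conditions: Ti(OiPr)4 (10 mol%), D-(−)-diethyl tartrate (12 mol%), t-BuOOH (2 equiv), 4 Å MS, CH2Cl2, −20 °C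
Reagents that add atoms: tert-butyl hydroperoxide, CC(C)(C)OO
Why: Sharpless asymmetric epoxidation, which touches only the allylic-alcohol alkene; L-(+)-tartrate gives the (2S,3S) epoxide with geraniol-type alcohols, so the D-(−) ligand should give (2R,3R) under catalyst control and set the carbon that becomes C2.

**Step 4**
Reactants: 5 (2R,3R)-2,3-epoxygeranylgeraniol
Product: 6 (2S,3R)-2-(iodomethyl)-3-methyl-3-[(3E,7E)-4,8,12-trimethyltrideca-3,7,11-trien-1-yl]oxirane
Conditions: PPh3, imidazole, I2, Et2O/MeCN, 0 °C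
Reagents that add atoms: iodine, [I][I]
Why: Appel-type iodination of the primary alcohol through its alkoxyphosphonium salt, mild enough to leave the epoxide and both stereocentres untouched (the C2 descriptor changes only through CIP priority).

**Step 5**
Reactants: 6 epoxy iodide
Product: 7 (3R,6E,10E)-3,7,11,15-tetramethylhexadeca-1,6,10,14-tetraen-3-ol, (R)-geranyllinalool
Conditions: Zn dust, EtOH, reflux; aq. NH4Cl work-up
Reagents that add atoms: none
Why: Zinc-mediated reductive ring opening (β-elimination) of a 2,3-epoxy iodide, in which zinc inserts into C–I and the adjacent epoxide C–O bond breaks to give the vinyl group, while the C3–O bond is kept so (3R) is carried over unchanged.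

**Step 6**
Reactants: 7 (R)-geranyllinalool; 3 (3-bromo-4-chloro-2-methylphenoxy)triisopropylsilane
Product: 9 (3R,6E,10E)-1-[6-chloro-2-methyl-3-(triisopropylsilyloxy)phenyl]-3,7,11,15-tetramethylhexadeca-6,10,14-trien-3-ol, via borane adduct 8 (not isolated)
Conditions: 9-BBN (2.2 equiv), THF, 0 °C to rt; then 3, PdCl2(dppf) (5 mol%), aq. K3PO4, THF/DMF, 60 °C
Reagents that add atoms: none
Why: 9-BBN hydroborates the monosubstituted alkene anti-Markovnikov and leaves the trisubstituted alkenes alone (the extra equivalent allows for the free OH), and the B-alkyl Suzuki–Miyaura coupling then proceeds at C–Br because zerovalent palladium inserts into C–Br much faster than into C–Cl with this ligand.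

**Step 7**
Reactants: 9 chloroarene carbinol
Product: 14 (R)-2,5,8-trimethyl-6-(triisopropylsilyloxy)-2-[(3E,7E)-4,8,12-trimethyltrideca-3,7,11-trien-1-yl]chroman (6-O-TIPS-(R)-β-tocotrienol), via lithium alkoxide 10 (not isolated), via chloroaryllithium 11 (not isolated), via aryne alkoxide 12 (not isolated), via chromanyllithium 13 (not isolated)
Conditions: n-BuLi (1.05 equiv), THF (dilute), −78 °C; lithium 2,2,6,6-tetramethylpiperidide (LiTMP, 2.5 equiv), −78 to −10 °C; then MeI (6 equiv), −78 °C to rt
Reagents that add atoms: iodomethane, CI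
Why: n-BuLi first gives lithium alkoxide 10, then LiTMP removes the single ring hydrogen ortho to chlorine (C8–H) to give 11, which loses LiCl to the C8–C8a aryne 12. The tethered tertiary alkoxide adds to C8a in a 6-exo-dig closure that forms O1–C8a and the dihydropyran ring and leaves the carbanion at C8 (13), which CH3I methylates to form C8–CH3. The closest known reaction type is the base-induced benzyne cyclisation of halogenoarylalkanols to chromans with electrophilic trapping of the resulting aryllithium. No stereocentre is formed, and C2 keeps its (R) configuration because the alkoxide acts as nucleophile under basic conditions and the C2–O bond is never ionised. The step needs one aryne and one direction of addition: the only hydrogen ortho to chlorine is at C8, the three-atom tether lets oxygen reach C8a only, and the bulky TIPS group disfavours lithiation at C7. Forming the alkoxide with n-BuLi limits the amine to one equivalent, and the hindered amine is a slow proton donor at low temperature, so the C8 anion should survive until methylation.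

**Step 8**
Reactants: 14 6-O-TIPS-(R)-β-tocotrienol
Product: 15 (R)-β-tocotrienol, (2R)-2,5,8-trimethyl-2-[(3E,7E)-4,8,12-trimethyltrideca-3,7,11-trien-1-yl]chroman-6-ol
Conditions: TBAF, AcOH (1:1), THF, 0 °C to rt, argon
Reagents that add atoms: none
Why: Fluoride cleavage of the aryl silyl ether, buffered with acetic acid so that the electron-rich phenoxide is protonated at once; the alkenes and the C2 ether stereocentre are inert to these conditions.

**Compound list**

1 | 3-bromo-2-methylphenol | Cc1c(O)cccc1Br | starting material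
2 | 3-bromo-4-chloro-2-methylphenol | Cc1c(O)ccc(Cl)c1Br | intermediate
3 | (3-bromo-4-chloro-2-methylphenoxy)triisopropylsilane | Cc1c(O[Si](C(C)C)(C(C)C)C(C)C)ccc(Cl)c1Br | intermediate
4 | (2E,6E,10E)-geranylgeraniol | CC(C)=CCC/C(C)=C/CC/C(C)=C/CC/C(C)=C/CO | starting material
5 | (2R,3R)-2,3-epoxygeranylgeraniol | CC(C)=CCC/C(C)=C/CC/C(C)=C/CC[C@@]1(C)O[C@@H]1CO | intermediate
6 | (2S,3R)-2-(iodomethyl)-3-methyl-3-[(3E,7E)-4,8,12-trimethyltrideca-3,7,11-trien-1-yl]oxirane | CC(C)=CCC/C(C)=C/CC/C(C)=C/CC[C@@]1(C)O[C@@H]1CI | intermediate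
7 | (3R,6E,10E)-3,7,11,15-tetramethylhexadeca-1,6,10,14-tetraen-3-ol, (R)-geranyllinalool | CC(C)=CCC/C(C)=C/CC/C(C)=C/CC[C@](O)(C)C=C | intermediate
8 | (3S,6E,10E)-1-(9-borabicyclo[3.3.1]nonan-9-yl)-3,7,11,15-tetramethylhexadeca-6,10,14-trien-3-ol (same geometry at C3 as 7; descriptor changes by priority only) | CC(C)=CCC/C(C)=C/CC/C(C)=C/CC[C@](O)(C)CCB1C2CCCC1CCC2 | intermediate
9 | (3R,6E,10E)-1-[6-chloro-2-methyl-3-(triisopropylsilyloxy)phenyl]-3,7,11,15-tetramethylhexadeca-6,10,14-trien-3-ol | CC(C)=CCC/C(C)=C/CC/C(C)=C/CC[C@](O)(C)CCc1c(C)c(O[Si](C(C)C)(C(C)C)C(C)C)ccc1Cl | intermediate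
10 | lithium alkoxide of 9 | CC(C)=CCC/C(C)=C/CC/C(C)=C/CC[C@](O[Li])(C)CCc1c(C)c(O[Si](C(C)C)(C(C)C)C(C)C)ccc1Cl | intermediate
11 | lithium alkoxide of 9 lithiated at the ring carbon ortho to chlorine (C8) | CC(C)=CCC/C(C)=C/CC/C(C)=C/CC[C@](O[Li])(C)CCc1c(C)c(O[Si](C(C)C)(C(C)C)C(C)C)cc([Li])c1Cl | intermediate
12 | lithium alkoxide bearing the C8–C8a aryne | CC(C)=CCC/C(C)=C/CC/C(C)=C/CC[C@](O[Li])(C)CCC1=C(C)C(O[Si](C(C)C)(C(C)C)C(C)C)=CC#C1 | intermediate
13 | (R)-8-lithio-2,5-dimethyl-6-(triisopropylsilyloxy)-2-[(3E,7E)-4,8,12-trimethyltrideca-3,7,11-trien-1-yl]chroman | CC(C)=CCC/C(C)=C/CC/C(C)=C/CC[C@]1(C)CCc2c(C)c(O[Si](C(C)C)(C(C)C)C(C)C)cc([Li])c2O1 | intermediate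
14 | 6-O-triisopropylsilyl-(R)-β-tocotrienol | CC(C)=CCC/C(C)=C/CC/C(C)=C/CC[C@]1(C)CCc2c(C)c(O[Si](C(C)C)(C(C)C)C(C)C)cc(C)c2O1 | intermediate
15 | (R)-β-tocotrienol | CC(C)=CCC/C(C)=C/CC/C(C)=C/CC[C@]1(C)CCc2c(C)c(O)cc(C)c2O1 | target

**Step count and risks**

Total step count: 8. Longest linear sequence: 6 steps (4 to 15 through steps 3, 4, 5, 6, 7 and 8).

Most likely to fail, first: step 7. The C8 carbanion may be protonated by tetramethylpiperidine before methylation. Deprotonation may also occur at the C5 methyl or at C7, and the amide may add to the aryne between molecules. The fallback sets out from 9 and comes back at 14. Palladium-catalysed intramolecular C–O coupling of the aryl chloride with the tertiary alcohol (Pd(OAc)2, 2-(di-tert-butylphosphino)-1,1'-binaphthyl, Cs2CO3, toluene, 80 °C) closes the ring without any aryne and should give (R)-2,5-dimethyl-6-(triisopropylsilyloxy)-2-[(3E,7E)-4,8,12-trimethyltrideca-3,7,11-trien-1-yl]chroman F1. This is the same compound that an early proton quench of 13 would leave, so it also recovers material from a partly failed step 7. Directed ortho-lithiation of F1 next to O1 (n-BuLi, TMEDA, Et2O, 0 °C; C7 is shielded by the TIPS group) regenerates 13, and MeI then gives 14.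

Second: step 6. Oxidative addition and transmetalation at a bromide flanked by CH3 and Cl may be slow, so that protodeboronation or β-hydride elimination of the alkylborane takes over; the free OH may also divert 9-BBN. The fallback sets out from 7 (with 3) and comes back at 9, replacing the borane by an alkylzinc (Negishi coupling).
- 7 is silylated (TESOTf, 2,6-lutidine, CH2Cl2, −78 °C) to (R)-geranyllinalool triethylsilyl ether F2.
- Hydroboration–oxidation (9-BBN, THF; then NaOH, H2O2) gives (3R,6E,10E)-3,7,11,15-tetramethyl-3-(triethylsilyloxy)hexadeca-6,10,14-trien-1-ol F3.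
- PPh3, imidazole, I2 gives the primary iodide, (3R,6E,10E)-1-iodo-3,7,11,15-tetramethyl-3-(triethylsilyloxy)hexadeca-6,10,14-triene F4.
- Zinc insertion (Zn dust, LiCl, THF, 40 °C) gives the alkylzinc iodide of F4, F5.
- Coupling of F5 with 3 (Pd(OAc)2, SPhos, THF, rt; C–Br reacts before C–Cl) gives the triethylsilyl ether of 9, F6.
- Camphorsulfonic acid (cat.) in MeOH at 0 °C removes the triethylsilyl group and leaves the aryl TIPS ether, giving 9.

Third: step 1. Chlorination may go partly ortho to OH (C6) or twice, giving isomers that are hard to separate. The fallback sets out from 1 and comes back at 2, fixing the para position through nitrogen.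
- Nitrosation (NaNO2, aq. H2SO4, 0 °C), which is strongly para-selective, gives 3-bromo-2-methyl-4-nitrosophenol F7.
- Reduction (Na2S2O4, aq. EtOH) gives 4-amino-3-bromo-2-methylphenol F8.
- Diazotisation (NaNO2, HCl, 0 °C) gives 2-bromo-4-hydroxy-3-methylbenzenediazonium chloride F9.
- Sandmeyer chlorination (CuCl, HCl, 60 °C) gives 2.

**Further compounds**

F1 | step 7 | (R)-2,5-dimethyl-6-(triisopropylsilyloxy)-2-[(3E,7E)-4,8,12-trimethyltrideca-3,7,11-trien-1-yl]chroman | CC(C)=CCC/C(C)=C/CC/C(C)=C/CC[C@]1(C)CCc2c(C)c(O[Si](C(C)C)(C(C)C)C(C)C)ccc2O1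
F2 | step 6 | (3R,6E,10E)-3,7,11,15-tetramethyl-3-(triethylsilyloxy)hexadeca-1,6,10,14-tetraene | CC(C)=CCC/C(C)=C/CC/C(C)=C/CC[C@](O[Si](CC)(CC)CC)(C)C=C
F3 | step 6 | (3R,6E,10E)-3,7,11,15-tetramethyl-3-(triethylsilyloxy)hexadeca-6,10,14-trien-1-ol | CC(C)=CCC/C(C)=C/CC/C(C)=C/CC[C@](O[Si](CC)(CC)CC)(C)CCO
F4 | step 6 | (3R,6E,10E)-1-iodo-3,7,11,15-tetramethyl-3-(triethylsilyloxy)hexadeca-6,10,14-triene | CC(C)=CCC/C(C)=C/CC/C(C)=C/CC[C@](O[Si](CC)(CC)CC)(C)CCI
F5 | step 6 | [(3R,6E,10E)-3,7,11,15-tetramethyl-3-(triethylsilyloxy)hexadeca-6,10,14-trien-1-yl]zinc iodide | CC(C)=CCC/C(C)=C/CC/C(C)=C/CC[C@](O[Si](CC)(CC)CC)(C)CC[Zn]I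
F6 | step 6 | triethylsilyl ether of 9 | CC(C)=CCC/C(C)=C/CC/C(C)=C/CC[C@](O[Si](CC)(CC)CC)(C)CCc1c(C)c(O[Si](C(C)C)(C(C)C)C(C)C)ccc1Cl
F7 | step 1 | 3-bromo-2-methyl-4-nitrosophenol | Cc1c(O)ccc(N=O)c1Br
F8 | step 1 | 4-amino-3-bromo-2-methylphenol | Cc1c(O)ccc(N)c1Br
F9 | step 1 | 2-bromo-4-hydroxy-3-methylbenzenediazonium chloride | Cc1c(O)ccc([N+]#N)c1Br.[Cl-]
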